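The five-membered ring O–C7–C8–C3'–C4' and its exocyclic C9 are read as a contracted flavanone. C9 is the former C4 carbonyl carbon of a six-membered chroman-4-one, so the disconnection is the C8–C3' bond. An iodine(III)-induced oxidative 1,2-aryl shift in trimethyl orthoformate moves the benzo carbon C3' from C9 to C8. In one operation it contracts the pyranone to the dihydrobenzofuran, expels C9 as a methyl ester and sets C8 trans to C7. The precursor is (R)-6-bromo-8-methoxy-3',4',5'-trimethoxyflavanone, obtained by catalytic asymmetric arylation of a chromone; its single stereocentre becomes C7. A Heck reaction and one double ester reduction complete the target.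

Key step: step 4

Assumption: the facial sense in step 3 is taken from the model for (S)-t-BuPyOx with cyclic enones, which predicts 2R here. Should the chromone respond in the opposite sense, (R)-t-BuPyOx is used and nothing else changes.

Step 1
Reactants: 1 1-(2-hydroxy-3-methoxyphenyl)ethan-1-one
Product: 2 1-(5-bromo-2-hydroxy-3-methoxyphenyl)ethan-1-one
Conditions: NBS (1.05 equiv), MeCN, 0 °C → rt
Reagents that add atoms: N-bromosuccinimide O=C1CCC(=O)N1Br
Why: Electrophilic aromatic bromination: the free phenol directs NBS to its open para position C5 (the same outcome as in the bromination of o-vanillin), while the hydrogen-bonded acetyl group stays untouched in the absence of acid or light.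

Step 2
Reactants: 2 1-(5-bromo-2-hydroxy-3-methoxyphenyl)ethan-1-one
Product: 4 6-bromo-8-methoxy-4H-chromen-4-one, via enaminone 3 (not isolated)
Conditions: Me2NCH(OMe)2 (2 equiv), toluene, 100 °C; concentrate; conc. HCl, CH2Cl2, 40 °C
Reagents that add atoms: N,N-dimethylformamide dimethyl acetal CN(C)C(OC)OC
Why: Condensation of the acetyl CH3 with the amide acetal gives the vinylogous amide 3, and acid then triggers conjugate addition of the phenol and loss of dimethylamine (enaminone route to chromones), which adds the one carbon that becomes C2.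

Step 3
Reactants: 4 6-bromo-8-methoxy-4H-chromen-4-one; 5 3,4,5-trimethoxyphenylboronic acid
Product: 6 (2R)-6-bromo-8-methoxy-2-(3,4,5-trimethoxyphenyl)-2,3-dihydro-4H-chromen-4-one
Conditions: Pd(OCOCF3)2 (5 mol %), (S)-t-BuPyOx (6 mol %), NH4PF6 (30 mol %), H2O (5 equiv), ClCH2CH2Cl, 60 °C; recrystallisation if the ee needs raising
Reagents that add atoms: none
Why: Pd(II)-catalysed asymmetric conjugate addition of an arylboronic acid (Hayashi–Miyaura-type 1,4-arylation): the cationic aryl–Pd(PyOx) complex inserts the C2=C3 bond on the face left open by the tert-butyl group and so should set C2 as R, the redox-neutral Pd(II) cycle spares the C–Br bond, and the base-free medium avoids racemisation by retro-oxa-Michael opening.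

Step 4
Reactants: 6 (2R)-6-bromo-8-methoxy-2-(3,4,5-trimethoxyphenyl)-2,3-dihydro-4H-chromen-4-one
Product: 10 methyl (2R,3R)-5-bromo-7-methoxy-2-(3,4,5-trimethoxyphenyl)-2,3-dihydro-1-benzofuran-3-carboxylate, via enol ether 7 (not isolated), via iodane 8 (not isolated), via orthoester 9 (not isolated)
Conditions: HC(OMe)3 (solvent), conc. H2SO4 (cat.), rt, 30 min; PhI(OAc)2 (1.2 equiv), 0 °C → rt; then H2O, then aq. NaHCO3
Reagents that add atoms: trimethyl orthoformate COC(OC)OC; water O
Why: Acid and trimethyl orthoformate convert ketone 6 into enol ether 7, PhI(OAc)2 adds to its C3 on the face anti to the C2 aryl group while methanol caps C4, and in the resulting trans-diequatorial iodane 8 the benzo carbon C4a shifts from C4 to C3 with loss of iodobenzene, leaving a dimethoxycarbenium ion that is trapped as orthoester 9 and hydrolysed to ester 10 on work-up. The closest known reaction type is the hypervalent-iodine (or thallium(III)) oxidative 1,2-aryl rearrangement of aryl ketones in trimethyl orthoformate, which on flavanones is known as a ring contraction to trans-2-aryl-2,3-dihydrobenzofuran-3-carboxylates. The five-membered ring closes not by cyclisation of an open chain but by the 1,2-shift itself, through a spiro phenonium bridge (3-exo-tet attack of C4a on C3, then cleavage of C4–C4a), so that six ring atoms become five and C4 ends outside the ring as C9. The new stereocentre C3 (C8 of the target) is controlled by C2: anti addition of iodine followed by inversion in the shift places the ester trans to the aryl group, and C2 itself is not touched. The step needs migration of C4a in preference to a 2→3 shift of the trimethoxyphenyl ring and to simple dehydrogenation of C2–C3; the equatorial C3–I bond is antiperiplanar to C4–C4a but gauche to the C2–aryl bond, C4a is activated by the ortho ring oxygen O1, and the two methoxy groups on C4 stabilise the charge that the shift leaves behind. Attack of iodine(III) on the arenes is held back because the enol ether is formed first and is the most nucleophilic π system, the A ring carries bromine and no free phenol is present.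

Step 5
Reactants: 10 methyl (2R,3R)-5-bromo-7-methoxy-2-(3,4,5-trimethoxyphenyl)-2,3-dihydro-1-benzofuran-3-carboxylate; 11 methyl acrylate
Product: 12 methyl (2R,3R)-7-methoxy-5-[(E)-3-methoxy-3-oxoprop-1-en-1-yl]-2-(3,4,5-trimethoxyphenyl)-2,3-dihydro-1-benzofuran-3-carboxylate
Conditions: Pd2(dba)3 (1.5 mol %), [HP(t-Bu)3]BF4 (6 mol %), Cy2NMe (1.2 equiv), dioxane, rt → 50 °C
Reagents that add atoms: none
Why: Mizoroki–Heck reaction: oxidative addition into the C–Br bond, syn insertion of the acrylate and syn β-hydride elimination give the E-cinnamate, and the bulky electron-rich phosphine allows a temperature and a hindered amine base at which the acidic C3–H is not removed, the trans ester being the more stable epimer in any case.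

Step 6
Reactants: 12 methyl (2R,3R)-7-methoxy-5-[(E)-3-methoxy-3-oxoprop-1-en-1-yl]-2-(3,4,5-trimethoxyphenyl)-2,3-dihydro-1-benzofuran-3-carboxylate
Product: 13 (-)-(7R,8S,7'E)-3,4,5,5'-tetramethoxy-4',7-epoxy-8,3'-neolign-7'-ene-9,9'-diol
Conditions: DIBAL-H (6 equiv), CH2Cl2, −78 → 0 °C; aq. Rochelle salt
Reagents that add atoms: none
Why: DIBAL-H reduces the saturated and the α,β-unsaturated ester by 1,2-hydride delivery to the two primary alcohols without touching the E-alkene, the aryl ethers or the two stereocentres, since the reagent is Lewis acidic and not basic.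

Compound list
1 | 1-(2-hydroxy-3-methoxyphenyl)ethan-1-one | CC(=O)c1cccc(OC)c1O | starting material
2 | 1-(5-bromo-2-hydroxy-3-methoxyphenyl)ethan-1-one | CC(=O)c1cc(Br)cc(OC)c1O | intermediate
3 | (E)-1-(5-bromo-2-hydroxy-3-methoxyphenyl)-3-(dimethylamino)prop-2-en-1-one | CN(C)/C=C/C(=O)c1cc(Br)cc(OC)c1O | intermediate
4 | 6-bromo-8-methoxy-4H-chromen-4-one | O=C1C=COc2c(OC)cc(Br)cc12 | intermediate
5 | 3,4,5-trimethoxyphenylboronic acid | COc1cc(B(O)O)cc(OC)c1OC | starting material
6 | (2R)-6-bromo-8-methoxy-2-(3,4,5-trimethoxyphenyl)-2,3-dihydro-4H-chromen-4-one | COc1cc([C@@H]2Oc3c(OC)cc(Br)cc3C(=O)C2)cc(OC)c1OC | intermediate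
7 | (2R)-6-bromo-4,8-dimethoxy-2-(3,4,5-trimethoxyphenyl)-2H-chromene | COc1cc([C@@H]2Oc3c(OC)cc(Br)cc3C(OC)=C2)cc(OC)c1OC | intermediate
8 | (2S,3S)-3-[acetoxy(phenyl)-λ3-iodanyl]-6-bromo-4,4,8-trimethoxy-2-(3,4,5-trimethoxyphenyl)chromane (2,3-trans) | COc1cc([C@@H]2Oc3c(OC)cc(Br)cc3C(OC)(OC)[C@H]2I(OC(C)=O)c4ccccc4)cc(OC)c1OC | intermediate
9 | (2R,3R)-5-bromo-7-methoxy-3-(trimethoxymethyl)-2-(3,4,5-trimethoxyphenyl)-2,3-dihydro-1-benzofuran (trans) | COc1cc([C@@H]2Oc3c(OC)cc(Br)cc3[C@H]2C(OC)(OC)OC)cc(OC)c1OC | intermediate
10 | methyl (2R,3R)-5-bromo-7-methoxy-2-(3,4,5-trimethoxyphenyl)-2,3-dihydro-1-benzofuran-3-carboxylate (trans) | COc1cc([C@@H]2Oc3c(OC)cc(Br)cc3[C@H]2C(=O)OC)cc(OC)c1OC | intermediate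
11 | methyl acrylate | C=CC(=O)OC | starting material
12 | methyl (2R,3R)-7-methoxy-5-[(E)-3-methoxy-3-oxoprop-1-en-1-yl]-2-(3,4,5-trimethoxyphenyl)-2,3-dihydro-1-benzofuran-3-carboxylate | COc1cc([C@@H]2Oc3c(OC)cc(/C=C/C(=O)OC)cc3[C@H]2C(=O)OC)cc(OC)c1OC | intermediate
13 | (-)-(7R,8S,7'E)-3,4,5,5'-tetramethoxy-4',7-epoxy-8,3'-neolign-7'-ene-9,9'-diol | COc1cc([C@@H]2Oc3c(OC)cc(/C=C/CO)cc3[C@H]2CO)cc(OC)c1OC | target

Total step count: 6
Longest linear sequence: 6 steps (1 → 2 → 4 → 6 → 10 → 12 → 13)

Steps most likely to fail

Step 4.
- What may go wrong: the electron-rich trimethoxyphenyl ring may migrate from C2 to C3 instead of the benzo carbon. The C2–C3 bond may simply be dehydrogenated. Iodine(III) may be arylated by the B ring. Strong acid may ionise the benzylic C2–O bond and erode the enantiomeric purity.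
- Fallback: it sets out from 6 and comes back at 10, and it keeps the six-to-five contraction but changes the mechanism to a photochemical Wolff rearrangement.
- Kinetic deprotonation of 6 (LiHMDS, THF, −78 °C) and acylation with 2,2,2-trifluoroethyl trifluoroacetate should give the 3-trifluoroacetyl flavanone F1. Detrifluoroacetylative diazo transfer (MsN3, Et3N, H2O, MeCN, rt) should convert it into the 3-diazoflavanone F2.
- Irradiation (365 nm, MeOH, rt) expels nitrogen. Only the carbonyl-bound benzo carbon can shift to the carbene centre of the s-Z-locked diazoketone, so the B ring cannot compete. The ring-contracted ketene F3 adds methanol to give 10 together with the cis ester F4.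
- Catalytic DBU in CH2Cl2 should equilibrate F4 to the more stable trans ester 10, so C3 is set under thermodynamic control from C2.

Step 3.
- What may go wrong: insertion into the electron-rich chromone may be slow, the electron-rich boronic acid may undergo protodeboronation, and facial selectivity may be insufficient.
- Fallback: it sets out from 2 and comes back at 6, and it replaces asymmetric C–C bond formation by a resolution.
- Claisen–Schmidt condensation of 2 with commercial 3,4,5-trimethoxybenzaldehyde (KOH, EtOH, rt) should give the 2'-hydroxychalcone F5.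
- Oxa-Michael cyclisation (NaOAc, EtOH, reflux) should give the racemic flavanone F6.
- Kinetic resolution follows by Noyori asymmetric transfer hydrogenation (RuCl[(S,S)-TsDPEN](p-cymene), HCO2H/Et3N, EtOAc, rt, stopped near half conversion). It should reduce the matched (2S)-ketone to the cis-flavan-4-ol F7 and leave (2R)-6, which is separated by chromatography.

Step 5.
- What may go wrong: the base may remove the acidic C3–H, followed by β-elimination of the phenoxide (ring opening with loss of both stereocentres) or by epimerisation. Oxidative addition to the electron-rich aryl bromide may be sluggish.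
- Fallback: it sets out from 10 and comes back at 13 with the same number of steps. It removes the acidic C–H before the palladium step and brings in the side chain as a preformed E-alkenyl metal.
- Reduction of 10 (DIBAL-H, CH2Cl2, −78 → 0 °C) should give the bromo alcohol F8.
- Stille coupling of F8 with (E)-3-(tributylstannyl)prop-2-en-1-ol (Pd(PPh3)4, toluene, 100 °C, no base) should give 13 directly with retention of the alkene geometry.

Further compounds
F1 | step 4 | (2R)-6-bromo-8-methoxy-3-(trifluoroacetyl)-2-(3,4,5-trimethoxyphenyl)chroman-4-one (C3 not defined, enolisable) | COc1cc([C@@H]2Oc3c(OC)cc(Br)cc3C(=O)C2C(=O)C(F)(F)F)cc(OC)c1OC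
F2 | step 4 | (2S)-6-bromo-3-diazo-8-methoxy-2-(3,4,5-trimethoxyphenyl)chroman-4-one (geometry at C2 as in 6, descriptor changed by priority) | COc1cc([C@@H]2Oc3c(OC)cc(Br)cc3C(=O)C2=[N+]=[N-])cc(OC)c1OC
F3 | step 4 | (2S)-[5-bromo-7-methoxy-2-(3,4,5-trimethoxyphenyl)-1-benzofuran-3(2H)-ylidene]methanone, the ring-contracted ketene (geometry at C2 as in 6) | COc1cc([C@@H]2Oc3c(OC)cc(Br)cc3C2=C=O)cc(OC)c1OC
F4 | step 4 | methyl (2R,3S)-5-bromo-7-methoxy-2-(3,4,5-trimethoxyphenyl)-2,3-dihydro-1-benzofuran-3-carboxylate (cis) | COc1cc([C@@H]2Oc3c(OC)cc(Br)cc3[C@@H]2C(=O)OC)cc(OC)c1OC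
F5 | step 3 | (E)-1-(5-bromo-2-hydroxy-3-methoxyphenyl)-3-(3,4,5-trimethoxyphenyl)prop-2-en-1-one | COc1cc(/C=C/C(=O)c2cc(Br)cc(OC)c2O)cc(OC)c1OC
F6 | step 3 | rac-6-bromo-8-methoxy-2-(3,4,5-trimethoxyphenyl)-2,3-dihydro-4H-chromen-4-one | COc1cc(C2Oc3c(OC)cc(Br)cc3C(=O)C2)cc(OC)c1OC
F7 | step 3 | (2S,4S)-6-bromo-8-methoxy-2-(3,4,5-trimethoxyphenyl)chroman-4-ol (2,4-cis) | COc1cc([C@H]2Oc3c(OC)cc(Br)cc3[C@@H](O)C2)cc(OC)c1OC
F8 | step 5 | [(2R,3S)-5-bromo-7-methoxy-2-(3,4,5-trimethoxyphenyl)-2,3-dihydro-1-benzofuran-3-yl]methanol (trans) | COc1cc([C@@H]2Oc3c(OC)cc(Br)cc3[C@H]2CO)cc(OC)c1OC
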